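## Retrosynthetic overview

1. Endgame: target 26 ⇐ 25 (C8 angelate, C6‑OTBS) ⇐ 22. The C1‑OH/C10‑H pair of 22 comes from a vinylogous Mukaiyama hydration (H to C10, O2 to C1) of the C1=C10 bond of dienone 20.
2. Key disconnection: 20 ⇐ acyclic allene‑yne 19 + CO by an allenic Pauson–Khand [2+2+1]. C1–C5 closes the seven‑membered ring (rhodacycle), then C3–C4 and C2–C3 close the cyclopentenone (carbonylation); both rings form in this one step.
3. Enabling feature: the ring C1–C2–C3(=O)–C4(CH3)=C5, fused at C1/C5 to the seven‑membered ring, has an unsubstituted CH2 (C2) beside the carbonyl and a carbinol C1 beside the methine C10. C3 is therefore CO, C4=C5 a methyl alkyne, and C2–C1–C10 a terminal allene whose inner double bond survives as the hydration site.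
4. 19 ⇐ terminal epoxide 14 + 3‑methoxyprop‑1‑yne (C9–C10 bond), then copper‑catalysed SN2′ methylation to the allene and acetylation of C11‑OH.
5. 14 ⇐ Evans syn‑aldol of a crotonyl imide with but‑2‑ynal (C6, C7), MeMgBr (C11), iodocarbonate cyclisation (C8).

Key step: step 13

Remarks:
- Ring carbons are numbered as in guaianes: C1–C5 five‑membered ring, C5–C10 plus C1 seven‑membered ring, C11 the side‑chain carbinol carbon. β is the face of the C10 methyl.
- The C7 descriptor is R in 20–25 and S in 26 only because the CIP ranking of C6 and C8 changes on desilylation.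
- But‑2‑ynal (4) is taken as purchased material; it is also available in one operation from but‑2‑yn‑1‑ol with MnO2.

## Route

Step 1
Reactants: 1 (R)-4-benzyl-1,3-oxazolidin-2-one; 2 (E)-but-2-enoyl chloride
Product: 3 (4R)-4-benzyl-3-[(E)-but-2-enoyl]-1,3-oxazolidin-2-one
Conditions: n-BuLi, THF, −78 °C; then 2, −78 → 0 °C
Reagents that add atoms: none
Why: N‑acylation of the lithiated oxazolidinone (Evans imide formation); no stereocentre is formed.

Step 2
Reactants: 3; 4 but-2-ynal
Product: 6 (4R)-4-benzyl-3-[(2R,3R)-2-ethenyl-3-hydroxyhex-4-ynoyl]-1,3-oxazolidin-2-one, via boron dienolate 5 (not isolated)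
Conditions: Bu2BOTf, Et3N, CH2Cl2, −78 → 0 °C; 4, −78 °C; then pH 7 buffer, MeOH, H2O2, 0 °C
Reagents that add atoms: none
Why: Evans syn‑aldol: γ‑deprotonation gives the Z(O) dibutylboron dienolate, which attacks the ynal at its α‑carbon through a Zimmerman–Traxler chair on the face away from the benzyl group, setting C7 and C6 as the (2R,3R) syn pair.

Step 3
Reactants: 6
Product: 7 methyl (2R,3R)-2-ethenyl-3-hydroxyhex-4-ynoate
Conditions: Sm(OTf)3 (10 mol%), MeOH, rt
Reagents that add atoms: methanol, CO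
Why: Lewis‑acid‑catalysed methanolysis of the exocyclic imide carbonyl, activated by chelation to the β‑hydroxyl; the near‑neutral conditions should avoid retro‑aldol and migration of the α‑vinyl group into conjugation.

Step 4
Reactants: 7
Product: 9 (3R,4R)-3-ethenyl-2-methylhept-5-yne-2,4-diol, via methyl ketone 8 (not isolated)
Conditions: MeMgBr (4.5 equiv), LaCl3·2LiCl (30 mol%), THF, −20 → 0 °C
Reagents that add atoms: methylmagnesium bromide, C[Mg]Br
Why: Double Grignard addition to the ester builds the C11 dimethylcarbinol; the lanthanum salt suppresses enolisation at C7 and the C6 magnesium alkoxide disfavours retro‑aldol.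

Step 5
Reactants: 9
Product: 10 tert-butyl (3R,4R)-3-ethenyl-2-hydroxy-2-methylhept-5-yn-4-yl carbonate
Conditions: Boc2O (1.3 equiv), DMAP (10 mol%), MeCN, 0 °C → rt
Reagents that add atoms: di-tert-butyl dicarbonate, CC(C)(C)OC(=O)OC(=O)OC(C)(C)C
Why: DMAP‑catalysed carbonate formation is selective for the secondary propargylic hydroxyl over the hindered tertiary one.

Step 6
Reactants: 10
Product: 11 (4S,5S,6R)-5-(2-hydroxypropan-2-yl)-4-(iodomethyl)-6-(prop-1-yn-1-yl)-1,3-dioxan-2-one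
Conditions: IBr (1.3 equiv), PhMe/CH2Cl2, −85 °C; aq. Na2S2O3/NaHCO3
Reagents that add atoms: iodine monobromide, IBr
Why: Iodocarbonate cyclisation (6‑exo‑trig) of a homoallylic tert‑butyl carbonate: the chair with propynyl, the C7 substituent and the developing CH2I all equatorial sets C8 with O8 1,3‑syn to O6 and anti to C11; the terminal alkene should react before the alkyne, which is deactivated by the propargylic carbonate.

Step 7
Reactants: 11
Product: 13 (3S,4R)-2-methyl-3-[(2S)-oxiran-2-yl]hept-5-yne-2,4-diol, via iodo triol 12 (not isolated)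
Conditions: K2CO3 (3 equiv), MeOH, rt
Reagents that add atoms: none
Why: Carbonate methanolysis followed by Williamson closure of the C8 alkoxide onto C9; no bond to C8 is broken, so its configuration is retained.

Step 8
Reactants: 13
Product: 14 (3R,4R)-4-[tert-butyl(dimethyl)silyl]oxy-2-methyl-3-[(2S)-oxiran-2-yl]hept-5-yn-2-ol
Conditions: TBSCl, imidazole, DMF, 0 °C → rt
Reagents that add atoms: tert-butyldimethylsilyl chloride, CC(C)(C)[Si](C)(C)Cl
Why: Silylation is selective for the secondary hydroxyl over the tertiary one; the epoxide is inert to these conditions.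

Step 9
Reactants: 14; 15 3-methoxyprop-1-yne
Product: 16 (3R,4R)-3-[(1R)-1-[tert-butyl(dimethyl)silyl]oxybut-2-yn-1-yl]-8-methoxy-2-methyloct-6-yne-2,4-diol
Conditions: 15 (3 equiv), n-BuLi, THF, −78 °C; BF3·OEt2 (3 equiv); then 14, −78 °C
Reagents that add atoms: none
Why: Yamaguchi–Hirao BF3‑promoted alkynylation at the terminal epoxide carbon C9 forms the C9–C10 bond without touching C8; the tertiary alkoxide cannot open the epoxide (4‑exo or 5‑endo only).

Step 10
Reactants: 16
Product: 17 (3R,4R)-3-[(1R)-1-[tert-butyl(dimethyl)silyl]oxybut-2-yn-1-yl]-8-methoxy-2-methyl-4-[(triethylsilyl)oxy]oct-6-yn-2-ol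
Conditions: TESCl, imidazole, DMAP (cat.), CH2Cl2, 0 °C → rt
Reagents that add atoms: chlorotriethylsilane, CC[Si](Cl)(CC)CC
Why: Silylation is selective for the secondary C8 hydroxyl over the tertiary C11 hydroxyl, and differentiates O8 (TES) from O6 (TBS) for the endgame.

Step 11
Reactants: 17
Product: 18 (3R,4R)-3-[(1R)-1-[tert-butyl(dimethyl)silyl]oxybut-2-yn-1-yl]-2,6-dimethyl-4-[(triethylsilyl)oxy]octa-6,7-dien-2-ol
Conditions: MeMgBr (4 equiv), CuBr·SMe2 (10 mol%), P(OEt)3 (20 mol%), Et2O, 0 °C → rt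
Reagents that add atoms: methylmagnesium bromide, C[Mg]Br
Why: Copper‑catalysed SN2′ substitution of a primary propargylic methyl ether (syn‑carbocupration with methyl to C10, then β‑alkoxide elimination) gives the 1,1‑disubstituted terminal allene; the secondary propargylic silyl ether at C6 is a far poorer leaving group.

Step 12
Reactants: 18
Product: 19 (3R,4R)-3-[(1R)-1-[tert-butyl(dimethyl)silyl]oxybut-2-yn-1-yl]-2,6-dimethyl-4-[(triethylsilyl)oxy]octa-6,7-dien-2-yl acetate
Conditions: EtMgBr (1.1 equiv), THF, 0 °C; then Ac2O (3 equiv), 0 °C → rt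
Reagents that add atoms: acetic anhydride, CC(=O)OC(C)=O
Why: Acylation of the preformed magnesium alkoxide overcomes the hindrance of the tertiary C11 carbinol; silyl ethers, alkyne and allene are inert.

Step 13
Reactants: 19
Product: 20 (6R,7R,8R)-11-acetoxy-6-[tert-butyl(dimethyl)silyl]oxy-8-[(triethylsilyl)oxy]guaia-1(10),4-dien-3-one
Conditions: [Rh(CO)2Cl]2 (5 mol%), CO (1 atm), PhMe (0.01 M), 90 °C
Reagents that add atoms: carbon monoxide, [C-]#[O+]
Why: Monovalent rhodium binds the alkyne and the distal C1=C2 bond of the allene and undergoes oxidative cyclisation to a rhodacyclopentene, forming C1–C5; CO insertion and reductive elimination then form C3–C4 and C2–C3, the closest known reaction type being the rhodium‑catalysed allenic Pauson–Khand cyclocarbonylation of allene‑ynes to bicyclo[5.3.0]decadienones. The seven‑membered ring closes in the oxidative cyclisation (exo with respect to the alkyne, with the proximal allene bond C1=C10 left inside the ring), and the five‑membered ring closes in the carbonylative reductive elimination ([2+2+1]). No stereocentre is created; C6, C7 and C8 pass through unchanged and C1/C10 stay sp2 for step 14. The step needs distal over proximal allene selectivity, which the rhodium carbonyl chloride catalyst and the methyl group on the proximal carbon C10 secure, and carbonylation over cycloisomerisation, which is secured because the distal terminus C2 is an unsubstituted CH2 (no β‑hydrogen in the rhodacycle for an Alder‑ene path) under CO. The three branching substituents on the five‑atom tether favour the folded conformer, and high dilution suppresses intermolecular reaction.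

Step 14
Reactants: 20
Product: 22 (1R,6R,7R,8R,10S)-11-acetoxy-6-[tert-butyl(dimethyl)silyl]oxy-1-hydroxy-8-[(triethylsilyl)oxy]guai-4-en-3-one, via hydroperoxide 21 (not isolated)
Conditions: Mn(dpm)3 (20 mol%), PhSiH3 (2.5 equiv), O2 (1 atm), i-PrOH/CH2Cl2, 0 °C → rt; then PPh3 (1.5 equiv)
Reagents that add atoms: dioxygen, O=O
Why: Vinylogous Mukaiyama hydration by metal‑hydride hydrogen‑atom transfer: H adds to the δ‑carbon C10 from the face opposite the C6/C8 silyloxy groups (10α‑H, methyl β), the delocalised C1–C5–C4–C3–O radical captures O2 at C1 on the same open face, anti to the new C10 methyl, to give the conjugated γ‑hydroperoxy enone, and PPh3 reduces it to the 1α‑alcohol.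

Step 15
Reactants: 22
Product: 23 (1R,6R,7R,8R,10S)-11-acetoxy-6-[tert-butyl(dimethyl)silyl]oxy-1,8-dihydroxyguai-4-en-3-one
Conditions: PPTS (20 mol%), MeOH/CH2Cl2, 0 °C
Reagents that add atoms: none
Why: Acid‑catalysed methanolysis removes the secondary TES ether much faster than the secondary TBS ether; the tertiary acetate and the tertiary C1 alcohol (a cation at C1 would be conjugated to the enone) should be stable.

Step 16
Reactants: 23; 24 angelic acid, (Z)-2-methylbut-2-enoic acid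
Product: 25 (1R,6R,7R,8R,10S)-11-acetoxy-6-[tert-butyl(dimethyl)silyl]oxy-1-hydroxy-8-[(Z)-2-methylbut-2-enoyl]oxyguai-4-en-3-one
Conditions: 24, 2,4,6-trichlorobenzoyl chloride, Et3N, PhMe, rt; filter; then 23, PhMe, 80 °C
Reagents that add atoms: none
Why: Yamaguchi esterification with the preformed mixed anhydride and no DMAP or free amine, the variant used to keep the Z geometry of angelates; only the secondary C8 hydroxyl reacts, the tertiary C1 hydroxyl does not.

Step 17
Reactants: 25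
Product: 26 (1R,6R,7S,8R,10S)-11-acetoxy-8-[(Z)-2-methylbut-2-enoyl]oxy-1,6-dihydroxyguai-4-en-3-one (target)
Conditions: HF·pyridine, pyridine, THF, 0 °C → rt
Reagents that add atoms: none
Why: Fluoride‑mediated cleavage of the C6 TBS ether under buffered acidic conditions, which should not promote acetyl migration or angelate isomerisation.

## Compound list

1 | (R)-4-benzyl-1,3-oxazolidin-2-one | O=C1N[C@H](Cc2ccccc2)CO1 | starting material
2 | (E)-but-2-enoyl chloride | C/C=C/C(Cl)=O | starting material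
3 | (4R)-4-benzyl-3-[(E)-but-2-enoyl]-1,3-oxazolidin-2-one | C/C=C/C(=O)N1C(=O)OC[C@H]1Cc1ccccc1 | intermediate
4 | but-2-ynal | CC#CC=O | starting material
5 | dibutylboron Z(O)-dienolate of 3 | C=C/C=C(\OB(CCCC)CCCC)N1C(=O)OC[C@H]1Cc1ccccc1 | intermediate (not isolated)
6 | (4R)-4-benzyl-3-[(2R,3R)-2-ethenyl-3-hydroxyhex-4-ynoyl]-1,3-oxazolidin-2-one | CC#C[C@H](O)[C@@H](C=C)C(=O)N1C(=O)OC[C@H]1Cc1ccccc1 | intermediate
7 | methyl (2R,3R)-2-ethenyl-3-hydroxyhex-4-ynoate | CC#C[C@H](O)[C@@H](C=C)C(=O)OC | intermediate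
8 | (3R,4R)-3-ethenyl-4-hydroxyhept-5-yn-2-one | CC#C[C@H](O)[C@@H](C=C)C(C)=O | intermediate (not isolated)
9 | (3R,4R)-3-ethenyl-2-methylhept-5-yne-2,4-diol | CC#C[C@H](O)[C@@H](C=C)C(C)(C)O | intermediate
10 | tert-butyl (3R,4R)-3-ethenyl-2-hydroxy-2-methylhept-5-yn-4-yl carbonate | CC#C[C@H](OC(=O)OC(C)(C)C)[C@@H](C=C)C(C)(C)O | intermediate
11 | (4S,5S,6R)-5-(2-hydroxypropan-2-yl)-4-(iodomethyl)-6-(prop-1-yn-1-yl)-1,3-dioxan-2-one | CC#C[C@@H]1OC(=O)O[C@H](CI)[C@H]1C(C)(C)O | intermediate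
12 | (2S,3S,4R)-3-(2-hydroxypropan-2-yl)-1-iodohept-5-yne-2,4-diol | CC#C[C@H](O)[C@H](C(C)(C)O)[C@H](O)CI | intermediate (not isolated)
13 | (3S,4R)-2-methyl-3-[(2S)-oxiran-2-yl]hept-5-yne-2,4-diol | CC#C[C@H](O)[C@H](C(C)(C)O)[C@H]1CO1 | intermediate
14 | (3R,4R)-4-[tert-butyl(dimethyl)silyl]oxy-2-methyl-3-[(2S)-oxiran-2-yl]hept-5-yn-2-ol | CC#C[C@H](O[Si](C)(C)C(C)(C)C)[C@H](C(C)(C)O)[C@H]1CO1 | intermediate
15 | 3-methoxyprop-1-yne | COCC#C | starting material
16 | (3R,4R)-3-[(1R)-1-[tert-butyl(dimethyl)silyl]oxybut-2-yn-1-yl]-8-methoxy-2-methyloct-6-yne-2,4-diol | CC#C[C@H](O[Si](C)(C)C(C)(C)C)[C@H](C(C)(C)O)[C@H](O)CC#CCOC | intermediate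
17 | (3R,4R)-3-[(1R)-1-[tert-butyl(dimethyl)silyl]oxybut-2-yn-1-yl]-8-methoxy-2-methyl-4-[(triethylsilyl)oxy]oct-6-yn-2-ol | CC#C[C@H](O[Si](C)(C)C(C)(C)C)[C@H](C(C)(C)O)[C@H](O[Si](CC)(CC)CC)CC#CCOC | intermediate
18 | (3R,4R)-3-[(1R)-1-[tert-butyl(dimethyl)silyl]oxybut-2-yn-1-yl]-2,6-dimethyl-4-[(triethylsilyl)oxy]octa-6,7-dien-2-ol | CC#C[C@H](O[Si](C)(C)C(C)(C)C)[C@H](C(C)(C)O)[C@H](O[Si](CC)(CC)CC)CC(C)=C=C | intermediate
19 | (3R,4R)-3-[(1R)-1-[tert-butyl(dimethyl)silyl]oxybut-2-yn-1-yl]-2,6-dimethyl-4-[(triethylsilyl)oxy]octa-6,7-dien-2-yl acetate | CC#C[C@H](O[Si](C)(C)C(C)(C)C)[C@H](C(C)(C)OC(C)=O)[C@H](O[Si](CC)(CC)CC)CC(C)=C=C | intermediate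
20 | (6R,7R,8R)-11-acetoxy-6-[tert-butyl(dimethyl)silyl]oxy-8-[(triethylsilyl)oxy]guaia-1(10),4-dien-3-one | CC[Si](CC)(CC)O[C@@H]1CC(C)=C2CC(=O)C(C)=C2[C@H](O[Si](C)(C)C(C)(C)C)[C@@H]1C(C)(C)OC(C)=O | intermediate
21 | (1R,6R,7R,8R,10S)-11-acetoxy-6-[tert-butyl(dimethyl)silyl]oxy-1-hydroperoxy-8-[(triethylsilyl)oxy]guai-4-en-3-one | CC[Si](CC)(CC)O[C@@H]1C[C@H](C)[C@]2(OO)CC(=O)C(C)=C2[C@H](O[Si](C)(C)C(C)(C)C)[C@@H]1C(C)(C)OC(C)=O | intermediate (not isolated)
22 | (1R,6R,7R,8R,10S)-11-acetoxy-6-[tert-butyl(dimethyl)silyl]oxy-1-hydroxy-8-[(triethylsilyl)oxy]guai-4-en-3-one | CC[Si](CC)(CC)O[C@@H]1C[C@H](C)[C@]2(O)CC(=O)C(C)=C2[C@H](O[Si](C)(C)C(C)(C)C)[C@@H]1C(C)(C)OC(C)=O | intermediate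
23 | (1R,6R,7R,8R,10S)-11-acetoxy-6-[tert-butyl(dimethyl)silyl]oxy-1,8-dihydroxyguai-4-en-3-one | O[C@@H]1C[C@H](C)[C@]2(O)CC(=O)C(C)=C2[C@H](O[Si](C)(C)C(C)(C)C)[C@@H]1C(C)(C)OC(C)=O | intermediate
24 | angelic acid, (Z)-2-methylbut-2-enoic acid | C/C=C(/C)C(O)=O | starting material
25 | (1R,6R,7R,8R,10S)-11-acetoxy-6-[tert-butyl(dimethyl)silyl]oxy-1-hydroxy-8-[(Z)-2-methylbut-2-enoyl]oxyguai-4-en-3-one | C/C=C(/C)C(=O)O[C@@H]1C[C@H](C)[C@]2(O)CC(=O)C(C)=C2[C@H](O[Si](C)(C)C(C)(C)C)[C@@H]1C(C)(C)OC(C)=O | intermediate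
26 | (1R,6R,7S,8R,10S)-11-acetoxy-8-[(Z)-2-methylbut-2-enoyl]oxy-1,6-dihydroxyguai-4-en-3-one | C/C=C(/C)C(=O)O[C@@H]1C[C@H](C)[C@]2(O)CC(=O)C(C)=C2[C@H](O)[C@@H]1C(C)(C)OC(C)=O | target

## Step count and risks

Total step count: 17. Longest linear sequence: 17 steps (1 → 26).

Steps most likely to fail:

1. Step 14. What may go wrong: hydrogen‑atom delivery to the wrong alkene carbon, oxygen capture at C4 instead of C1, insufficient facial selectivity at C10 or C1, or plain 1,6‑reduction without oxygenation. The fallback sets out from 20 and comes back at 22. Dimethyldioxirane (acetone, 0 °C) should epoxidise the electron‑richer C1=C10 bond from the face opposite the C6/C8 silyloxy groups to give the 1α,10α‑epoxide F1. Silyl‑triflate‑mediated isomerisation (TMSOTf, 2,6‑lutidine, then DBU) should ionise at C10, the carbon not conjugated to the enone, and remove a C14 proton to give the 1α‑trimethylsilyloxy‑10(14)‑ene F2. Brief methanolysis (citric acid, MeOH, 0 °C) frees the tertiary allylic alcohol F3. Hydroxyl‑directed hydrogenation (H2, [Ir(cod)(PCy3)(py)]PF6, CH2Cl2) then delivers hydrogen to C10 from the face of the C1 hydroxyl and gives 22; the tetrasubstituted enone should not be reduced.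

2. Step 6. What may go wrong: iodonium attack on the alkyne with 5‑exo‑dig closure of the propargylic carbonate instead of the alkene pathway, or insufficient facial control at C8. The fallback sets out from 9 and comes back at 14. The secondary hydroxyl of 9 is silylated (TBSCl, imidazole, DMF) to F4. mCPBA (CH2Cl2, NaHCO3) epoxidises the terminal alkene, leaving the alkyne, to give 14 mixed with its C8 epimer F5. Hydrolytic kinetic resolution with (S,S)-(salen)Co(OAc) (trivalent cobalt) and about 0.55 equiv of water should hydrolyse F5 to the triol F6 under catalyst control, and 14 is separated from F6 by chromatography.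

3. Step 16. What may go wrong: Z to E isomerisation of the acyl donor to the tiglate, slow acylation of the hindered C8 hydroxyl, or acetyl migration from O11 to O8 on heating. The fallback sets out from 23 and comes back at 25. The C8 hydroxyl is esterified with 2-[bis(2,2,2-trifluoroethoxy)phosphoryl]propanoic acid (EDC·HCl, DMAP cat., CH2Cl2, 0 °C) to the phosphonate ester F7. Still–Gennari olefination (KHMDS, 18‑crown‑6, THF, −78 °C, then acetaldehyde) then builds the (Z)-2-methylbut-2-enoate in place and gives 25.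

## Further compounds

F1 | step 14 | (6R,7R,8R)-11-acetoxy-6-[tert-butyl(dimethyl)silyl]oxy-1α,10α-epoxy-8-[(triethylsilyl)oxy]guai-4-en-3-one | CC[Si](CC)(CC)O[C@@H]1C[C@@]3(C)O[C@]32CC(=O)C(C)=C2[C@H](O[Si](C)(C)C(C)(C)C)[C@@H]1C(C)(C)OC(C)=O
F2 | step 14 | (6R,7R,8R)-11-acetoxy-6-[tert-butyl(dimethyl)silyl]oxy-8-[(triethylsilyl)oxy]-1α-[(trimethylsilyl)oxy]guaia-4,10(14)-dien-3-one | CC[Si](CC)(CC)O[C@@H]1CC(=C)[C@]2(O[Si](C)(C)C)CC(=O)C(C)=C2[C@H](O[Si](C)(C)C(C)(C)C)[C@@H]1C(C)(C)OC(C)=O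
F3 | step 14 | (6R,7R,8R)-11-acetoxy-6-[tert-butyl(dimethyl)silyl]oxy-1α-hydroxy-8-[(triethylsilyl)oxy]guaia-4,10(14)-dien-3-one | CC[Si](CC)(CC)O[C@@H]1CC(=C)[C@]2(O)CC(=O)C(C)=C2[C@H](O[Si](C)(C)C(C)(C)C)[C@@H]1C(C)(C)OC(C)=O
F4 | step 6 | (3R,4R)-4-[tert-butyl(dimethyl)silyl]oxy-3-ethenyl-2-methylhept-5-yn-2-ol | CC#C[C@H](O[Si](C)(C)C(C)(C)C)[C@@H](C=C)C(C)(C)O
F5 | step 6 | (3R,4R)-4-[tert-butyl(dimethyl)silyl]oxy-2-methyl-3-[(2R)-oxiran-2-yl]hept-5-yn-2-ol | CC#C[C@H](O[Si](C)(C)C(C)(C)C)[C@H](C(C)(C)O)[C@@H]1CO1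
F6 | step 6 | (2R,3R)-3-[(1R)-1-[tert-butyl(dimethyl)silyl]oxybut-2-yn-1-yl]-4-methylpentane-1,2,4-triol | CC#C[C@H](O[Si](C)(C)C(C)(C)C)[C@H](C(C)(C)O)[C@@H](O)CO
F7 | step 16 | (1R,6R,7R,8R,10S)-11-acetoxy-8-[2-[bis(2,2,2-trifluoroethoxy)phosphoryl]propanoyl]oxy-6-[tert-butyl(dimethyl)silyl]oxy-1-hydroxyguai-4-en-3-one (epimers at the phosphonate carbon) | CC(C(=O)O[C@@H]1C[C@H](C)[C@]2(O)CC(=O)C(C)=C2[C@H](O[Si](C)(C)C(C)(C)C)[C@@H]1C(C)(C)OC(C)=O)P(=O)(OCC(F)(F)F)OCC(F)(F)F
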